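- I decided to judge this flask, closed, stirred and isothermal, by counting its nucleophile rather than by extending its curve; the south run is this same flask, followed so far.

| flask | electrophile | nucleophile | remark | time |
|---|---|---|---|---|
| south | 0.035 M | 0.028 M | the very flask that is asked about, followed so far |  |
| flask | 0.035 M | 0.0280 M |  | 3.0 d |

south run (percent of the electrophile charged)

| time / h | target / % |
|---|---|
| 3.00 | 20.3 |
| 8.00 | 28.8 |
| 20.0 | 29.3 |
| 40.0 | 25.4 |

(scatter of a reading: 0.3 percentage points)

- additions leave the volume as it is
- the numbers in the tables scatter with a standard deviation of 0.3 percentage points
- a reading or a percentage of target counts all its forms, free or not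

- larch: at 3.0 d take out 90 % of the acid set free then present, then wait 3.0 d
- birch: at 3.0 d add electrophile, 50.0 % of the amount charged, then wait 3.0 d
- elm: change nothing and wait 3.0 d more
- alder: at 3.0 d add nucleophile, 50.0 % of the amount charged, then wait 3.0 d

- target, in percent of the electrophile first charged, at 3.0 d
- which option adds most target ("none" when 2 percentage points or less is all one gets) (larch / birch / elm / alder / none)
- target present, in percent of the electrophile first charged, after larch
- target present, in percent of the electrophile first charged, after alder

- In the south run the target reached 29.3 % at 20.0 h, below the 80.0 % that one nucleophile per target would allow, so I assumed that the acid set free ties up a second nucleophile.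
- I therefore carried the cover C = 40.0 %, the share of the charged electrophile that the nucleophile can pay for at 2 nucleophile per target; it stands below 100 %, which makes the nucleophile the limiting reagent by my count.
- Elm changes no charge, so it leaves C alone. The readings fell from 29.3 % to 25.4 % between 20.0 h and 40.0 h, and that first-order pace carried on to 3.0 d gave me 20.2 % for now, so I expected waiting longer to lose target.
- Birch brings electrophile and no nucleophile, so by my count the target that can be paid for stays as it was, and I expected no gain.
- Larch brings no nucleophile either. On my assumption it could return what the acid held, but readings of target do not show that amount, so I booked no firm gain.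
- Alder would raise C by 20 percentage points to 60.0 %, and so I chose alder.
- The forecast gave 20.2 % for now, larch as best, 27 % after larch and 23 % after alder, on the ground that “Removing acid therefore restarts the reaction”; on the best option it parts from my choice.

    target → over-reaction product (k = 3.00 × 10⁻⁵ h⁻¹)
    electrophile + nucleophile → acid set free + target (k = 4.20 M⁻¹ h⁻¹)
    electrophile + target → side product (k = 1.20 M⁻¹ h⁻¹)
    nucleophile + acid set free ⇌ protonated nucleophile, settled at all times (K = 1600 M⁻¹)
    crystals ⇌ target, rate k5*(cs5 - [target]) while solid is left; crystals form when [target] > cs5 (solubility = 23.0 mM, k = 5.50 h⁻¹)

- The flask gave 20.6 % at 3.0 d, and alder was best: alder changed the target by 5.5 points, to 26.2 %, and larch by −2.1 points, to 18.5 %. At 3.00 d the flask held 58.7 % of the electrophile charged as side product, one side product counting as two, more than its 20.6 % as target. Its C was 40.0 %, and at 3.00 d the flask had 2.78 % of its nucleophile free beside 20.6 % of its electrophile; yet acid set free and protonated nucleophile together came to 50.0 % of the electrophile charged, more than C, with 0.00780 M of the acid still unbound. The neighbour flask with 0.11 M of nucleophile has C = 157 %, and at 3.00 d its electrophile stood at 0 % and its free nucleophile at 40.7 % of its charge, against the 36.4 % that this count leaves spare.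

The readings are calculated from invented constants.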